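Count the catalyst.

all flasks: substrate 0.10 M; other conformer 0.500 equiv; precatalyst 0.2 mol%; time 4.0 h

| charge | temperature | remark |
|---|---|---|
| summer | 90 °C |  |
| spring |  | at 110 °C until 2.0 h, from then on at 90 °C |
| noon | 110 °C |  |

- the best flask by amount of target, in percent of the substrate and other conformer together charged; "all alike" if 1.5 percentage points covers them all (summer / spring / noon / all alike)
- amount of target at the end, in percent of the substrate and other conformer together charged, summer
- amount of target at the end, in percent of the substrate and other conformer together charged, spring
- amount of target at the end, in percent of the substrate and other conformer together charged, noon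

- two of one species on the left: rate k times its square, two consumed each time
- the list of constants is for 110 °C, to be carried to other temperatures by the activation energies and enthalpies
- in a conversion other conformer counts as not yet reacted

    substrate ⇌ other conformer (K1 = 0.22, k1 = 3.33 × 10⁻⁵ s⁻¹, Ea1 = 126 kJ mol⁻¹, ΔH1 = −4.00 kJ mol⁻¹)
    substrate + free catalyst → free catalyst + target (k2 = 0.343 M⁻¹ s⁻¹, Ea2 = 50.0 kJ mol⁻¹)
    free catalyst + other conformer → free catalyst + isomer of the product (k3 = 0.396 M⁻¹ s⁻¹, Ea3 = 56.0 kJ mol⁻¹)
    2 free catalyst → spent catalyst (k4 = 0.642 M⁻¹ s⁻¹, Ea4 = 75.0 kJ mol⁻¹)
    precatalyst → free catalyst (k5 = 1.30 × 10⁻⁴ s⁻¹, Ea5 = 110 kJ mol⁻¹)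
    (constants at 110 °C)

Substrate turns into target on free catalyst, and free catalyst has to come out of precatalyst. So start with those two steps alone and charge 0.200 mM of precatalyst at noon, in 0.150 M of substrate and other conformer together. Summing free catalyst over the run gives 1.58 M·s at noon, and this sum is the catalyst dose. Target is then the step constant 0.343 M⁻¹ s⁻¹ times substrate times dose, which makes 36.1% of the charge.

Now add the death of free catalyst. It goes by the square, so treat it as pseudo-first-order, with a loss constant built from the mean free catalyst of the last round, and let release feed that loss. The first noon dose gives a constant of 1.41 × 10⁻⁴ s⁻¹, and the dose falls to 0.823 M·s. That dose is smaller than the one the constant was built from, so the loss constant drops to 7.34 × 10⁻⁵ s⁻¹ and the next round gives 1.09 M·s. The noon rounds swing around a midpoint of 0.958 M·s, which I take as my estimate.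

Last comes the conformer exchange. Other conformer is charged at 0.500 equiv against an equilibrium constant of 0.22, so it flows back into substrate, and I hold substrate at its charge. My noon figure is 21.9%.

Summer runs the same way at 90 °C. Release slows to 1.94 × 10⁻⁵ s⁻¹, the dose is 0.367 M·s, and the death constant is 0.176 M⁻¹ s⁻¹. In summer a loss constant of 8.96 × 10⁻⁶ s⁻¹ then trims the dose, in one round, to 0.352 M·s. With the step constant cooled to 0.145 M⁻¹ s⁻¹, summer gives 3.39%, so noon stands ahead of it. I stop short of spring, which I place between them.

The forecast says noon, with 3.5% for summer, 15.2% for spring and 22.3% for noon, on the ground that “Catalyst release is what limits these flasks”.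

The simulation gives noon as best, with 3.43% for summer, 15.5% for spring and 22.4% for noon.

Read back through the step constant with substrate held at its charge, noon's result is a dose of 0.978 M·s, against 1.58 M·s from release without death. Catalyst death and the short run are part of what holds noon back: with death struck out, noon reaches 32.4% at the end, and left for 40.0 h it reaches 54.4%. The dose carries to the neighbour of summer with 0.8 mol% of precatalyst. Release alone gives 1.47 M·s, and a loss constant of 3.58 × 10⁻⁵ s⁻¹ trims that to 1.24 M·s, or 12.0% of target, and that flask stands at 11.5%.

(The numbers of this flask were drawn at random within sensible limits, and the outcome is calculated.)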